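**Retrosynthetic overview**

1. Target 19 comes from 18 by hydrogenolysis of the two benzyl ethers on ring A.
2. Ring C of 18 is cut at O1–C8a and C4–C4a, giving aryne precursor 6 and formyl arylacetate enol 14. The feature used: C8a and C4a are adjacent ring-A carbons carrying O1 and the acyl carbon C4, and the C5 oxygen sits ortho to C4a. A 3-alkoxyaryne delivers exactly this pattern when an oxygen nucleophile adds meta to the alkoxy group and the resulting ortho carbanion is acylated.
3. 6 comes from phenol 1 by ortho-bromination, O-silylation, bromine–lithium exchange with retro-Brook shift, and triflation.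
4. 14 comes from 7, 9 and 12 by ring bromination, Pd-catalysed Reformatsky arylation and Claisen formylation.
5. Ring order: rings A and B are bought with 1 and 7; ring C is the only ring made, in step 7.

Key step: step 7

Remark: compounds 1, 7, 9 and 12 are taken as purchasable. Enol 14 is drawn as the hydrogen-bonded (Z)-enol; it equilibrates with the (E)-enol and the aldehyde tautomer, and all give the same enolate on deprotonation. The aryne precursor is made by bromination and silyl shift instead of directed ring lithiation, so that the benzylic CH2 groups never meet an alkyllithium above −100 °C.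

**Route**

Step 1
Reactants: 1 3,5-bis(benzyloxy)phenol
Product: 2 2-bromo-3,5-bis(benzyloxy)phenol
Conditions: NBS (1.0 equiv), i-Pr2NH (cat.), CH2Cl2, −78 °C to 0 °C
Reagents that add atoms: N-bromosuccinimide, O=C1CCC(=O)N1Br
Why: Electrophilic aromatic bromination under the amine-mediated NBS protocol places bromine ortho to the free OH; the equivalent C2/C6 positions are also less hindered than C4, which lies between two benzyloxy groups, and one equivalent at low temperature should hold the reaction at the monobromide.

Step 2
Reactants: 2 2-bromo-3,5-bis(benzyloxy)phenol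
Product: 3 [2-bromo-3,5-bis(benzyloxy)phenoxy]trimethylsilane
Conditions: HMDS, THF, 70 °C; evaporation, used crude
Reagents that add atoms: hexamethyldisilazane, C[Si](C)(C)N[Si](C)(C)C
Why: O-silylation of the phenol with HMDS is driven by loss of ammonia and gives the silyl ether needed for the silyl shift, with excess reagent removed by evaporation.

Step 3
Reactants: 3 [2-bromo-3,5-bis(benzyloxy)phenoxy]trimethylsilane
Product: 6 3,5-bis(benzyloxy)-2-(trimethylsilyl)phenyl trifluoromethanesulfonate, via aryllithium 4 (not isolated), via lithium silylphenoxide 5 (not isolated)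
Conditions: n-BuLi (1.05 equiv), THF, −100 °C to −78 °C; then Tf2O, −100 °C to −78 °C; aq. NaHCO3
Reagents that add atoms: trifluoromethanesulfonic anhydride, O=S(=O)(OS(=O)(=O)C(F)(F)F)C(F)(F)F
Why: Bromine–lithium exchange at −100 °C is far faster than deprotonation of the benzylic CH2 groups, aryllithium 4 undergoes a 1,3 O-to-C silyl shift (retro-Brook rearrangement) to phenoxide 5, and O-sulfonylation with Tf2O gives the ortho-silyl aryl triflate.

Step 4
Reactants: 7 1,2,3,5-tetramethoxybenzene
Product: 8 1-bromo-2,3,4,6-tetramethoxybenzene
Conditions: NBS (1.0 equiv), MeCN, 0 °C to rt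
Reagents that add atoms: N-bromosuccinimide, O=C1CCC(=O)N1Br
Why: Electrophilic aromatic bromination; the two free ring positions of 7 are equivalent by symmetry and strongly activated, so one equivalent of NBS should give a single monobromide.

Step 5
Reactants: 8 1-bromo-2,3,4,6-tetramethoxybenzene; 9 methyl bromoacetate
Product: 11 methyl 2-(2,3,4,6-tetramethoxyphenyl)acetate, via Reformatsky reagent 10 (not isolated)
Conditions: 9, Zn dust, TMSCl (cat.), THF, 40 °C; then 8, Pd2(dba)3 (2.5 mol%), XPhos (10 mol%), THF, 65 °C
Reagents that add atoms: none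
Why: Zinc insertion into 9 gives the Reformatsky reagent, which couples with the aryl bromide under zerovalent palladium catalysis (Negishi-type arylation of a zinc ester enolate); the bulky electron-rich biarylphosphine supports oxidative addition into the hindered, electron-rich C–Br bond, and the weakly basic zinc enolate avoids Claisen self-condensation.

Step 6
Reactants: 11 methyl 2-(2,3,4,6-tetramethoxyphenyl)acetate; 12 methyl formate
Product: 14 methyl (Z)-3-hydroxy-2-(2,3,4,6-tetramethoxyphenyl)prop-2-enoate, via sodium enolate 13 (not isolated)
Conditions: NaH (2.2 equiv), HCO2Me (5 equiv), THF, 0 °C to rt; then 1 M HCl, 0 °C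
Reagents that add atoms: none
Why: Crossed Claisen condensation; the ester enolate of 11 is formylated by non-enolisable methyl formate, the product is drained off as the stabilised sodium enolate 13, and acidification gives the intramolecularly hydrogen-bonded (Z)-enol.

Step 7
Reactants: 6 3,5-bis(benzyloxy)-2-(trimethylsilyl)phenyl trifluoromethanesulfonate (1.5 equiv); 14 methyl (Z)-3-hydroxy-2-(2,3,4,6-tetramethoxyphenyl)prop-2-enoate
Product: 18 5,7-bis(benzyloxy)-3-(2,3,4,6-tetramethoxyphenyl)chromen-4-one, via cesium enolate 15 (not isolated), via 3,5-bis(benzyloxy)benzyne 16 (not isolated), via aryl anion 17 (not isolated)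
Conditions: CsF (4 equiv), THF, 65 °C
Reagents that add atoms: none
Why: Proposed new method: fluoride deprotonates 14 to cesium enolate 15 and, by attack on silicon with loss of triflate, turns 6 into aryne 16; the enolate oxygen adds to the aryne carbon that becomes C8a (O1–C8a), and the aryl anion 17 formed at C4a attacks the cis ester carbonyl and expels methoxide (C4–C4a). The closest known reaction type is the fluoride-induced annulation of arynes with salicylate esters to xanthones, in which O-arylation is followed by acyl capture of the aryl anion; replacing the phenoxide by the oxygen of a formyl ester enolate has not been shown. Ring C closes by a 6-exo-trig addition–elimination at the ester, and no stereocentre is created. Site selectivity on the aryne comes from the C5 benzyloxy group, which polarises the triple bond so that the nucleophile enters at the remote carbon and the negative charge develops next to the C5–O bond, the C7 benzyloxy group having only a minor influence. Oxygen rather than carbon arylation is required, since carbon attack would lead to insertion of the aryne into the C–CHO bond; it should be favoured by the fully substituted enolate carbon, shielded on both faces by the twisted 2,6-dimethoxyaryl ring, and by the loosely paired cesium counter-ion. Closure also needs oxygen and ester on the same side of the enolate double bond, which the cation-chelated (Z)-enolate provides, and THF, a poor proton donor in which CsF dissolves sparingly, keeps the aryne concentration low and limits protonation of 17.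

Step 8
Reactants: 18 5,7-bis(benzyloxy)-3-(2,3,4,6-tetramethoxyphenyl)chromen-4-one
Product: 19 5,7-dihydroxy-3-(2,3,4,6-tetramethoxyphenyl)chromen-4-one
Conditions: H2 (1 atm), 10% Pd/C, EtOAc–MeOH, rt
Reagents that add atoms: none
Why: Hydrogenolysis of the two benzylic C–O bonds over palladium on carbon frees the 5- and 7-hydroxyl groups; the aryl methyl ethers are inert and the hindered C2=C3 bond of the vinylogous ester should reduce much more slowly, so the reaction is stopped after uptake of two equivalents of hydrogen.

**Compound list**

1 | 3,5-bis(benzyloxy)phenol | Oc1cc(OCc2ccccc2)cc(OCc2ccccc2)c1 | starting material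
2 | 2-bromo-3,5-bis(benzyloxy)phenol | Oc1cc(OCc2ccccc2)cc(OCc2ccccc2)c1Br | intermediate
3 | [2-bromo-3,5-bis(benzyloxy)phenoxy]trimethylsilane | C[Si](C)(C)Oc1cc(OCc2ccccc2)cc(OCc2ccccc2)c1Br | intermediate
4 | [2,4-bis(benzyloxy)-6-(trimethylsilyloxy)phenyl]lithium, formed in the flask | C[Si](C)(C)Oc1cc(OCc2ccccc2)cc(OCc2ccccc2)c1[Li] | intermediate
5 | lithium 3,5-bis(benzyloxy)-2-(trimethylsilyl)phenoxide, formed in the flask | [Li+].[O-]c1cc(OCc2ccccc2)cc(OCc2ccccc2)c1[Si](C)(C)C | intermediate
6 | 3,5-bis(benzyloxy)-2-(trimethylsilyl)phenyl trifluoromethanesulfonate | C[Si](C)(C)c1c(OCc2ccccc2)cc(OCc2ccccc2)cc1OS(=O)(=O)C(F)(F)F | intermediate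
7 | 1,2,3,5-tetramethoxybenzene | COc1cc(OC)c(OC)c(OC)c1 | starting material
8 | 1-bromo-2,3,4,6-tetramethoxybenzene (2-bromo-1,3,4,5-tetramethoxybenzene) | COc1cc(OC)c(Br)c(OC)c1OC | intermediate
9 | methyl bromoacetate | COC(=O)CBr | starting material
10 | bromo(2-methoxy-2-oxoethyl)zinc, Reformatsky reagent formed in the flask | COC(=O)C[Zn]Br | intermediate
11 | methyl 2-(2,3,4,6-tetramethoxyphenyl)acetate | COC(=O)Cc1c(OC)cc(OC)c(OC)c1OC | intermediate
12 | methyl formate | COC=O | starting material
13 | sodium (Z)-3-methoxy-3-oxo-2-(2,3,4,6-tetramethoxyphenyl)prop-1-en-1-olate, formed in the flask | [Na+].[O-]/C=C(\C(=O)OC)c1c(OC)cc(OC)c(OC)c1OC | intermediate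
14 | methyl (Z)-3-hydroxy-2-(2,3,4,6-tetramethoxyphenyl)prop-2-enoate | O/C=C(\C(=O)OC)c1c(OC)cc(OC)c(OC)c1OC | intermediate
15 | cesium (Z)-3-methoxy-3-oxo-2-(2,3,4,6-tetramethoxyphenyl)prop-1-en-1-olate, formed in the flask | [Cs+].[O-]/C=C(\C(=O)OC)c1c(OC)cc(OC)c(OC)c1OC | intermediate
16 | 3,5-bis(benzyloxy)benzyne (1,2-didehydro-3,5-bis(benzyloxy)benzene), formed in the flask | C1#CC(OCc2ccccc2)=CC(OCc2ccccc2)=C1 | intermediate
17 | cesium 2,4-bis(benzyloxy)-6-{[(Z)-3-methoxy-3-oxo-2-(2,3,4,6-tetramethoxyphenyl)prop-1-en-1-yl]oxy}benzen-1-ide, formed in the flask | [Cs+].COC(=O)/C(=C\Oc1cc(OCc2ccccc2)cc(OCc2ccccc2)[c-]1)c1c(OC)cc(OC)c(OC)c1OC | intermediate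
18 | 5,7-bis(benzyloxy)-3-(2,3,4,6-tetramethoxyphenyl)chromen-4-one | COc1cc(OC)c(-c2coc3cc(OCc4ccccc4)cc(OCc4ccccc4)c3c2=O)c(OC)c1OC | intermediate
19 | 5,7-dihydroxy-3-(2,3,4,6-tetramethoxyphenyl)chromen-4-one | COc1cc(OC)c(-c2coc3cc(O)cc(O)c3c2=O)c(OC)c1OC | target

**Step count**

Total: 8 steps. Longest linear sequence: 5 steps (1 → 2 → 3 → 6 → 18 → 19, or 7 → 8 → 11 → 14 → 18 → 19).

**Steps most likely to fail**

Step 7 (proposed new method). Three processes could divert it. The enolate may add to the aryne through carbon, after which the aryl anion would attack the formyl group and the aryne would insert into the C–CHO bond. The aryl anion may be protonated before it reaches the ester. The enolate may react from its (E) geometry, from which ring closure is impossible. The fallback uses the classical deoxybenzoin route; it sets out from 11 and comes back at the target 19, so steps 6 to 8 are not needed. Saponification of 11 with LiOH in THF–water and acidification would give (2,3,4,6-tetramethoxyphenyl)acetic acid F1. Friedel–Crafts acylation of phloroglucinol with F1 in BF3·OEt2 at 80 °C would give the deoxybenzoin 2-(2,3,4,6-tetramethoxyphenyl)-1-(2,4,6-trihydroxyphenyl)ethan-1-one F2. One-carbon insertion and ring closure with DMF, BF3·OEt2 and MsCl at 60–90 °C would then give 19 directly, the 5- and 7-hydroxyl groups needing no protection.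

Step 5. Oxidative addition of zerovalent palladium into the doubly ortho-substituted, electron-rich C–Br bond may be slow, so that protodebromination and self-condensation of the zinc enolate outrun the coupling. The fallback avoids cross-coupling altogether; it sets out from 7 and comes back at 11, bypassing steps 4 and 5. Friedel–Crafts alkylation of 7 with methyl 2-chloro-2-(methylsulfanyl)acetate and SnCl4 in CH2Cl2 at 0 °C, through a sulfur-stabilised cation, would give methyl 2-(methylsulfanyl)-2-(2,3,4,6-tetramethoxyphenyl)acetate F3. Reductive desulfurisation with zinc dust in acetic acid would then give 11.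

Step 1. Bromination may also take place at C4 or run on to the dibromide, which would cut the supply of 2. The fallback places silicon by carbamate-directed metalation instead of through a bromide; it sets out from 1 and comes back at 6, bypassing steps 1 to 3. Isopropyl isocyanate and Et3N in CH2Cl2 would give 3,5-bis(benzyloxy)phenyl N-(propan-2-yl)carbamate F4. In-situ N-silylation (TMSOTf, TMEDA, Et2O), ortho-lithiation between the carbamate and a benzyloxy group (n-BuLi, TMEDA, −78 °C) and a TMSCl quench would give 3,5-bis(benzyloxy)-2-(trimethylsilyl)phenyl N-(propan-2-yl)carbamate F5. Carbamate cleavage with Et2NH and DBU in MeCN at 40 °C would give 3,5-bis(benzyloxy)-2-(trimethylsilyl)phenol F6, which is triflated in the same pot with PhNTf2 to give 6.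

**Further compounds**

F1 | step 7 | (2,3,4,6-tetramethoxyphenyl)acetic acid | OC(=O)Cc1c(OC)cc(OC)c(OC)c1OC
F2 | step 7 | 2-(2,3,4,6-tetramethoxyphenyl)-1-(2,4,6-trihydroxyphenyl)ethan-1-one | COc1cc(OC)c(CC(=O)c2c(O)cc(O)cc2O)c(OC)c1OC
F3 | step 5 | methyl 2-(methylsulfanyl)-2-(2,3,4,6-tetramethoxyphenyl)acetate | COC(=O)C(SC)c1c(OC)cc(OC)c(OC)c1OC
F4 | step 1 | 3,5-bis(benzyloxy)phenyl N-(propan-2-yl)carbamate | CC(C)NC(=O)Oc1cc(OCc2ccccc2)cc(OCc2ccccc2)c1
F5 | step 1 | 3,5-bis(benzyloxy)-2-(trimethylsilyl)phenyl N-(propan-2-yl)carbamate | CC(C)NC(=O)Oc1cc(OCc2ccccc2)cc(OCc2ccccc2)c1[Si](C)(C)C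
F6 | step 1 | 3,5-bis(benzyloxy)-2-(trimethylsilyl)phenol | Oc1cc(OCc2ccccc2)cc(OCc2ccccc2)c1[Si](C)(C)C
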